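**Assumption:** eremophilane-type numbering is used in the comments (C8 ketone, C3 and C9 acyloxy carbons, C4/C5 methyl-bearing carbons, C10 ring-fusion CH, C7 isopropenyl carbon; ring A = C1–C5/C10, ring B = C5–C10; β = face of the C5 methyl). Aqueous work-up is taken as water. The route is a paper design; it has not been run.

## Retrosynthetic overview

1. Target ⇐ ketol 30 by two late acylations (angelic mixed anhydride 17, then senecioyl chloride 33). Ketol 30 ⇐ enone 26 by Cu–H 1,4-reduction (cis ring fusion) and Rubottom oxidation at C9.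
2. Enone 26 ⇐ bicyclic enone 22 by α'-alkenylation with 2-bromopropene.
3. Ring B of 22 ⇐ intramolecular aldol condensation of 1,5-diketone 20 (the ring-closing step).
4. Diketone 20 ⇐ three-component union of ring-A enone 6, Me2CuLi and silyl vinyl ketone 13. Enone 6 ⇐ 4-methoxy-3-methylphenol; 13 ⇐ vinyltrimethylsilane; 17 ⇐ acetaldehyde.
5. Ring order: ring A is carried in from the arene of 1 (steps 1–5); ring B is closed second, by the aldol (step 14).

## Route

**Ring-A enone (steps 1–5)**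

Step 1
Reactants: 1 4-methoxy-3-methylphenol
Product: 2 4,4-dimethoxy-3-methylcyclohexa-2,5-dien-1-one
Conditions: PhI(OAc)2 (1.1 equiv), MeOH, 0 °C
Reagents that add atoms: methanol, CO
Why: Hypervalent-iodine oxidative dearomatisation of the para-methoxyphenol, with methanol trapping at the para carbon, gives the quinone monoketal; no stereocentre.

Step 2
Reactants: 2 4,4-dimethoxy-3-methylcyclohexa-2,5-dien-1-one
Product: 3 4,4-dimethoxy-3-methylcyclohex-2-en-1-one
Conditions: H2 (1 atm), RhCl(PPh3)3 (3 mol %), PhMe, 23 °C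
Reagents that add atoms: none
Why: Homogeneous hydrogenation reduces the unhindered disubstituted enone C=C much faster than the trisubstituted methyl-bearing one and does not hydrogenolyse the allylic ketal; no stereocentre.

Step 3
Reactants: 3 4,4-dimethoxy-3-methylcyclohex-2-en-1-one
Product: 4 (1R)-4,4-dimethoxy-3-methylcyclohex-2-en-1-ol
Conditions: RuCl[(R,R)-TsDPEN](p-cymene) (1 mol %), HCO2Na, n-Bu4NCl (cat.), CH2Cl2/H2O, 23 °C
Reagents that add atoms: none
Why: Noyori asymmetric transfer hydrogenation reduces only the C=O; with the alkene flank in the role of the aryl group of an aryl ketone, the (R,R)-catalyst is expected to give the (R)-carbinol, which becomes the C3–O centre.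

Step 4
Reactants: 4 (1R)-4,4-dimethoxy-3-methylcyclohex-2-en-1-ol
Product: 5 tert-butyl{[(1R)-4,4-dimethoxy-3-methylcyclohex-2-en-1-yl]oxy}dimethylsilane
Conditions: TBSCl, imidazole, DMF, 23 °C
Reagents that add atoms: tert-butyldimethylsilyl chloride, CC(C)(C)[Si](C)(C)Cl
Why: Standard silylation of the secondary allylic alcohol; the stereocentre is untouched.

Step 5
Reactants: 5 tert-butyl{[(1R)-4,4-dimethoxy-3-methylcyclohex-2-en-1-yl]oxy}dimethylsilane
Product: 6 (4R)-4-[(tert-butyldimethylsilyl)oxy]-2-methylcyclohex-2-en-1-one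
Conditions: PPTS (0.1 equiv), acetone/H2O (10:1), 23 °C
Reagents that add atoms: water, O
Why: Mild acid hydrolysis of the dimethyl ketal unmasks the ketone as an enone carrying the methyl on its α-carbon; the silyl ether and the carbinol centre survive PPTS.

**Annulation reagent (steps 6–9)**

Step 6
Reactants: 7 trimethyl(vinyl)silane
Product: 8 (1,2-dibromoethyl)trimethylsilane
Conditions: Br2, CH2Cl2, −78 °C
Reagents that add atoms: bromine, BrBr
Why: Electrophilic addition of bromine to the vinylsilane; the racemic centre is removed in step 7.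

Step 7
Reactants: 8 (1,2-dibromoethyl)trimethylsilane
Product: 9 (1-bromovinyl)trimethylsilane
Conditions: Et2NH, reflux
Reagents that add atoms: none
Why: Amine-induced E2 dehydrobromination removes the acidic α-silyl hydrogen and the primary bromide, giving the 1-bromovinylsilane.

Step 8
Reactants: 9 (1-bromovinyl)trimethylsilane; 10 acetaldehyde
Product: 12 3-(trimethylsilyl)but-3-en-2-ol, via vinyl Grignard reagent 11 (not isolated)
Conditions: Mg, THF, reflux; then 10, 0 °C
Reagents that add atoms: none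
Why: Grignard formation from the vinyl bromide and 1,2-addition to the aldehyde; the racemic carbinol centre is oxidised away in step 9.

Step 9
Reactants: 12 3-(trimethylsilyl)but-3-en-2-ol
Product: 13 3-(trimethylsilyl)but-3-en-2-one
Conditions: CrO3, H2SO4, H2O/acetone, 0 °C
Reagents that add atoms: none
Why: Jones oxidation of the secondary allylic alcohol gives the α-silyl vinyl ketone (Stork–Ganem Michael acceptor).

**Angeloyl donor (steps 10–12)**

Step 10
Reactants: 10 acetaldehyde; 14 methyl 2-[bis(2,2,2-trifluoroethoxy)phosphoryl]propanoate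
Product: 15 methyl (2Z)-2-methylbut-2-enoate
Conditions: KN(SiMe3)2, 18-crown-6, THF, −78 °C
Reagents that add atoms: none
Why: The Still–Gennari variant of the Horner–Wadsworth–Emmons olefination gives the Z-trisubstituted enoate by fast kinetic elimination from the trifluoroethyl phosphonate adduct.

Step 11
Reactants: 15 methyl (2Z)-2-methylbut-2-enoate
Product: 16 (2Z)-2-methylbut-2-enoic acid
Conditions: LiOH, THF/H2O, 23 °C; then 1 M HCl, 0 °C
Reagents that add atoms: lithium hydroxide, [Li+].[OH-]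
Why: Saponification at room temperature and cold acidification free angelic acid without Z-to-E isomerisation.

Step 12
Reactants: 16 (2Z)-2-methylbut-2-enoic acid
Product: 17 (2Z)-2-methylbut-2-enoic 2,4,6-trichlorobenzoic anhydride
Conditions: 2,4,6-Cl3C6H2COCl, Et3N, PhMe, 23 °C; filtration
Reagents that add atoms: 2,4,6-trichlorobenzoyl chloride, O=C(Cl)c1c(Cl)cc(Cl)cc1Cl
Why: Acylation of the carboxylate gives the Yamaguchi-type mixed anhydride, whose hindered aroyl carbonyl later directs attack to the angeloyl carbonyl.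

**Union and endgame (steps 13–20)**

Step 13
Reactants: 6 (4R)-4-[(tert-butyldimethylsilyl)oxy]-2-methylcyclohex-2-en-1-one; 13 3-(trimethylsilyl)but-3-en-2-one
Product: 19 (2R,3R,4R)-4-[(tert-butyldimethylsilyl)oxy]-2,3-dimethyl-2-[3-oxo-2-(trimethylsilyl)butyl]cyclohexan-1-one, via lithium enolate 18 (not isolated)
Conditions: MeLi (2.4 equiv), CuI (1.2 equiv), Et2O, −78 → −30 °C; then 13 (1.3 equiv), −78 → 0 °C
Reagents that add atoms: lithium dimethylcuprate (from MeLi and CuI), [Li+].C[Cu-]C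
Why: Cuprate conjugate addition anti to the γ-silyloxy group sets the C4 methyl trans to the C3–O, and Michael addition of the regiodefined enolate to the α-silyl vinyl ketone anti to that new methyl creates the quaternary C5 with the two methyls cis.

Step 14
Reactants: 19 (2R,3R,4R)-4-[(tert-butyldimethylsilyl)oxy]-2,3-dimethyl-2-[3-oxo-2-(trimethylsilyl)butyl]cyclohexan-1-one
Product: 22 (4aR,5R,6R)-6-[(tert-butyldimethylsilyl)oxy]-4a,5-dimethyl-4,4a,5,6,7,8-hexahydronaphthalen-2(3H)-one, via desilylated diketone 20 (not isolated), via aldol ketol 21 (not isolated)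
Conditions: KOH (5% in MeOH), 23 → 60 °C
Reagents that add atoms: none
Why: Methoxide cleaves the C–Si bond and the freed methyl ketone closes ring B by intramolecular aldol condensation of C9 onto the C10 ketone (Robinson annulation); no stereocentre is made or lost.

Step 15
Reactants: 22 (4aR,5R,6R)-6-[(tert-butyldimethylsilyl)oxy]-4a,5-dimethyl-4,4a,5,6,7,8-hexahydronaphthalen-2(3H)-one; 23 2-bromoprop-1-ene
Product: 26 (3S,4aR,5R,6R)-6-[(tert-butyldimethylsilyl)oxy]-4a,5-dimethyl-3-(prop-1-en-2-yl)-4,4a,5,6,7,8-hexahydronaphthalen-2(3H)-one, via lithium dienolate 24 (not isolated), via chlorozinc dienolate 25 (not isolated)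
Conditions: LiN(i-Pr)2 (1.1 equiv), THF, −78 °C; ZnCl2 (1.2 equiv), −78 → 0 °C; 23 (1.5 equiv), Pd(P(t-Bu)3)2 (5 mol %), 23 °C
Reagents that add atoms: none
Why: Kinetic deprotonation gives only the cross-conjugated C7 enolate, and Negishi-type Pd-catalysed α-alkenylation of its non-basic zinc enolate forms the C7–isopropenyl bond anti to the angular methyl (7α, pseudo-equatorial) without conjugating the new alkene.

Step 16
Reactants: 26 (3S,4aR,5R,6R)-6-[(tert-butyldimethylsilyl)oxy]-4a,5-dimethyl-3-(prop-1-en-2-yl)-4,4a,5,6,7,8-hexahydronaphthalen-2(3H)-one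
Product: 27 (3S,4aS,5R,6R,8aR)-6-[(tert-butyldimethylsilyl)oxy]-2-{[dimethyl(phenyl)silyl]oxy}-4a,5-dimethyl-3-(prop-1-en-2-yl)-3,4,4a,5,6,7,8,8a-octahydronaphthalene
Conditions: [(Ph3P)CuH]6 (5 mol %), PhMe2SiH (1.5 equiv), PhMe, 23 → 40 °C
Reagents that add atoms: dimethylphenylsilane, C[SiH](C)c1ccccc1
Why: Copper hydride 1,4-hydrosilylation touches only the enone and traps the enolate regiospecifically as the C8–C9 silyl enol ether; hydride is expected at C10 syn to the angular methyl (10βH, cis fusion), as in cuprate additions and hydrogenations of 4a-methyloctalones.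

Step 17
Reactants: 27 (3S,4aS,5R,6R,8aR)-6-[(tert-butyldimethylsilyl)oxy]-2-{[dimethyl(phenyl)silyl]oxy}-4a,5-dimethyl-3-(prop-1-en-2-yl)-3,4,4a,5,6,7,8,8a-octahydronaphthalene
Product: 30 (1R,3R,4aR,5R,6R,8aS)-6-[(tert-butyldimethylsilyl)oxy]-1-hydroxy-4a,5-dimethyl-3-(prop-1-en-2-yl)octahydronaphthalen-2(1H)-one, via silyloxy ketone 28 (not isolated), via 7-epi ketol 29 (not isolated)
Conditions: m-CPBA (1.05 equiv), NaHCO3, CH2Cl2, −20 °C; then K2CO3 (0.2 equiv), MeOH, 0 °C
Reagents that add atoms: 3-chloroperoxybenzoic acid, OOC(=O)c1cccc(Cl)c1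
Why: Rubottom oxidation on the convex β-face of the cis-fused enol ether, followed by 1,4-silyl shift, gives the 9β-oxygenated ketone; brief carbonate methanolysis frees the alcohol and equilibrates C7 (and C9) to the all-equatorial 7β,9β isomer of the cis-decalone.

Step 18
Reactants: 30 (1R,3R,4aR,5R,6R,8aS)-6-[(tert-butyldimethylsilyl)oxy]-1-hydroxy-4a,5-dimethyl-3-(prop-1-en-2-yl)octahydronaphthalen-2(1H)-one; 17 (2Z)-2-methylbut-2-enoic 2,4,6-trichlorobenzoic anhydride
Product: 31 (1R,3R,4aR,5R,6R,8aS)-6-[(tert-butyldimethylsilyl)oxy]-4a,5-dimethyl-2-oxo-3-(prop-1-en-2-yl)decahydronaphthalen-1-yl (2Z)-2-methylbut-2-enoate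
Conditions: 17 (3 equiv), PhMe, 75 °C (no DMAP)
Reagents that add atoms: none
Why: Acylation of the α-ketol by the preformed mixed anhydride without a nucleophilic catalyst transfers the angeloyl group without Z-to-E isomerisation; configuration at C9 is retained.

Step 19
Reactants: 31 (1R,3R,4aR,5R,6R,8aS)-6-[(tert-butyldimethylsilyl)oxy]-4a,5-dimethyl-2-oxo-3-(prop-1-en-2-yl)decahydronaphthalen-1-yl (2Z)-2-methylbut-2-enoate
Product: 32 (1R,3R,4aR,5R,6R,8aS)-6-hydroxy-4a,5-dimethyl-2-oxo-3-(prop-1-en-2-yl)decahydronaphthalen-1-yl (2Z)-2-methylbut-2-enoate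
Conditions: HF·pyridine, pyridine/THF, 0 → 23 °C
Reagents that add atoms: none
Why: Buffered fluoride desilylation under non-basic conditions leaves the angelate and the β,γ-unsaturated ketone untouched.

Step 20
Reactants: 32 (1R,3R,4aR,5R,6R,8aS)-6-hydroxy-4a,5-dimethyl-2-oxo-3-(prop-1-en-2-yl)decahydronaphthalen-1-yl (2Z)-2-methylbut-2-enoate; 33 3-methylbut-2-enoyl chloride
Product: 34 (1R,3R,4aR,5R,6R,8aS)-4a,5-dimethyl-6-[(3-methylbut-2-enoyl)oxy]-2-oxo-3-(prop-1-en-2-yl)decahydronaphthalen-1-yl (2Z)-2-methylbut-2-enoate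
Conditions: 33 (1.5 equiv), pyridine, DMAP (0.1 equiv), CH2Cl2, 0 °C
Reagents that add atoms: none
Why: Acylation of the equatorial C3 alcohol with the acid chloride under pyridine (no triethylamine, to avoid the vinylketene pathway and deconjugation) gives the senecioate with retention, completing the target.

## Compound list

1 | 4-methoxy-3-methylphenol | COc1ccc(O)cc1C | starting material
2 | 4,4-dimethoxy-3-methylcyclohexa-2,5-dien-1-one | COC1(OC)C=CC(=O)C=C1C | intermediate
3 | 4,4-dimethoxy-3-methylcyclohex-2-en-1-one | COC1(OC)CCC(=O)C=C1C | intermediate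
4 | (1R)-4,4-dimethoxy-3-methylcyclohex-2-en-1-ol | O[C@H]1C=C(C)C(OC)(OC)CC1 | intermediate
5 | tert-butyl{[(1R)-4,4-dimethoxy-3-methylcyclohex-2-en-1-yl]oxy}dimethylsilane | CC(C)(C)[Si](C)(C)O[C@H]1C=C(C)C(OC)(OC)CC1 | intermediate
6 | (4R)-4-[(tert-butyldimethylsilyl)oxy]-2-methylcyclohex-2-en-1-one | CC(C)(C)[Si](C)(C)O[C@H]1C=C(C)C(=O)CC1 | intermediate
7 | trimethyl(vinyl)silane | C=C[Si](C)(C)C | starting material
8 | (1,2-dibromoethyl)trimethylsilane (racemic) | C[Si](C)(C)C(Br)CBr | intermediate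
9 | (1-bromovinyl)trimethylsilane | C=C(Br)[Si](C)(C)C | intermediate
10 | acetaldehyde | CC=O | starting material
11 | [1-(trimethylsilyl)vinyl]magnesium bromide | C=C([Mg]Br)[Si](C)(C)C | intermediate (not isolated)
12 | 3-(trimethylsilyl)but-3-en-2-ol (racemic) | CC(O)C(=C)[Si](C)(C)C | intermediate
13 | 3-(trimethylsilyl)but-3-en-2-one | CC(=O)C(=C)[Si](C)(C)C | intermediate
14 | methyl 2-[bis(2,2,2-trifluoroethoxy)phosphoryl]propanoate (racemic) | COC(=O)C(C)P(=O)(OCC(F)(F)F)OCC(F)(F)F | starting material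
15 | methyl (2Z)-2-methylbut-2-enoate (methyl angelate) | C/C=C(/C)C(=O)OC | intermediate
16 | (2Z)-2-methylbut-2-enoic acid (angelic acid) | C/C=C(/C)C(=O)O | intermediate
17 | (2Z)-2-methylbut-2-enoic 2,4,6-trichlorobenzoic anhydride | C/C=C(/C)C(=O)OC(=O)c1c(Cl)cc(Cl)cc1Cl | intermediate
18 | lithium (3R,4R)-4-[(tert-butyldimethylsilyl)oxy]-2,3-dimethylcyclohex-1-en-1-olate | [Li]OC1=C(C)[C@@H](C)[C@H](O[Si](C)(C)C(C)(C)C)CC1 | intermediate (not isolated)
19 | (2R,3R,4R)-4-[(tert-butyldimethylsilyl)oxy]-2,3-dimethyl-2-[3-oxo-2-(trimethylsilyl)butyl]cyclohexan-1-one (epimer mixture at the silyl-bearing carbon) | CC(=O)C([Si](C)(C)C)C[C@@]1(C)C(=O)CC[C@@H](O[Si](C)(C)C(C)(C)C)[C@@H]1C | intermediate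
20 | (2R,3R,4R)-4-[(tert-butyldimethylsilyl)oxy]-2,3-dimethyl-2-(3-oxobutyl)cyclohexan-1-one | CC(=O)CC[C@@]1(C)C(=O)CC[C@@H](O[Si](C)(C)C(C)(C)C)[C@@H]1C | intermediate (not isolated)
21 | (4aR,5R,6R)-6-[(tert-butyldimethylsilyl)oxy]-8a-hydroxy-4a,5-dimethyloctahydronaphthalen-2(1H)-one (either C8a epimer) | O=C1CC[C@]2(C)[C@@H](C)[C@H](O[Si](C)(C)C(C)(C)C)CCC2(O)C1 | intermediate (not isolated)
22 | (4aR,5R,6R)-6-[(tert-butyldimethylsilyl)oxy]-4a,5-dimethyl-4,4a,5,6,7,8-hexahydronaphthalen-2(3H)-one | O=C1CC[C@]2(C)[C@@H](C)[C@H](O[Si](C)(C)C(C)(C)C)CCC2=C1 | intermediate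
23 | 2-bromoprop-1-ene | CC(Br)=C | starting material
24 | lithium (4aR,5R,6R)-6-[(tert-butyldimethylsilyl)oxy]-4a,5-dimethyl-4,4a,5,6,7,8-hexahydronaphthalen-2-olate (cross-conjugated dienolate) | [Li]OC1=CC[C@]2(C)[C@@H](C)[C@H](O[Si](C)(C)C(C)(C)C)CCC2=C1 | intermediate (not isolated)
25 | chlorozinc (4aR,5R,6R)-6-[(tert-butyldimethylsilyl)oxy]-4a,5-dimethyl-4,4a,5,6,7,8-hexahydronaphthalen-2-olate | Cl[Zn]OC1=CC[C@]2(C)[C@@H](C)[C@H](O[Si](C)(C)C(C)(C)C)CCC2=C1 | intermediate (not isolated)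
26 | (3S,4aR,5R,6R)-6-[(tert-butyldimethylsilyl)oxy]-4a,5-dimethyl-3-(prop-1-en-2-yl)-4,4a,5,6,7,8-hexahydronaphthalen-2(3H)-one (7α-isopropenyl) | O=C1[C@H](C(C)=C)C[C@]2(C)[C@@H](C)[C@H](O[Si](C)(C)C(C)(C)C)CCC2=C1 | intermediate
27 | (3S,4aS,5R,6R,8aR)-6-[(tert-butyldimethylsilyl)oxy]-2-{[dimethyl(phenyl)silyl]oxy}-4a,5-dimethyl-3-(prop-1-en-2-yl)-3,4,4a,5,6,7,8,8a-octahydronaphthalene (cis-fused, 10βH) | C=C(C)[C@@H]1C[C@@]2(C)[C@H](CC[C@@H](O[Si](C)(C)C(C)(C)C)[C@@H]2C)C=C1O[Si](C)(C)c1ccccc1 | intermediate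
28 | (1R,3S,4aR,5R,6R,8aS)-6-[(tert-butyldimethylsilyl)oxy]-1-{[dimethyl(phenyl)silyl]oxy}-4a,5-dimethyl-3-(prop-1-en-2-yl)octahydronaphthalen-2(1H)-one | C=C(C)[C@@H]1C[C@@]2(C)[C@H](CC[C@@H](O[Si](C)(C)C(C)(C)C)[C@@H]2C)[C@@H](O[Si](C)(C)c3ccccc3)C1=O | intermediate (not isolated)
29 | (1R,3S,4aR,5R,6R,8aS)-6-[(tert-butyldimethylsilyl)oxy]-1-hydroxy-4a,5-dimethyl-3-(prop-1-en-2-yl)octahydronaphthalen-2(1H)-one (7-epi ketol) | C=C(C)[C@@H]1C[C@@]2(C)[C@H](CC[C@@H](O[Si](C)(C)C(C)(C)C)[C@@H]2C)[C@@H](O)C1=O | intermediate (not isolated)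
30 | (1R,3R,4aR,5R,6R,8aS)-6-[(tert-butyldimethylsilyl)oxy]-1-hydroxy-4a,5-dimethyl-3-(prop-1-en-2-yl)octahydronaphthalen-2(1H)-one | C=C(C)[C@H]1C[C@@]2(C)[C@H](CC[C@@H](O[Si](C)(C)C(C)(C)C)[C@@H]2C)[C@@H](O)C1=O | intermediate
31 | (1R,3R,4aR,5R,6R,8aS)-6-[(tert-butyldimethylsilyl)oxy]-4a,5-dimethyl-2-oxo-3-(prop-1-en-2-yl)decahydronaphthalen-1-yl (2Z)-2-methylbut-2-enoate | C=C(C)[C@H]1C[C@@]2(C)[C@H](CC[C@@H](O[Si](C)(C)C(C)(C)C)[C@@H]2C)[C@@H](OC(=O)/C(C)=C\C)C1=O | intermediate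
32 | (1R,3R,4aR,5R,6R,8aS)-6-hydroxy-4a,5-dimethyl-2-oxo-3-(prop-1-en-2-yl)decahydronaphthalen-1-yl (2Z)-2-methylbut-2-enoate | C=C(C)[C@H]1C[C@@]2(C)[C@H](CC[C@@H](O)[C@@H]2C)[C@@H](OC(=O)/C(C)=C\C)C1=O | intermediate
33 | 3-methylbut-2-enoyl chloride | CC(C)=CC(Cl)=O | starting material
34 | (1R,3R,4aR,5R,6R,8aS)-4a,5-dimethyl-6-[(3-methylbut-2-enoyl)oxy]-2-oxo-3-(prop-1-en-2-yl)decahydronaphthalen-1-yl (2Z)-2-methylbut-2-enoate (CNP0164025.2) | C=C(C)[C@H]1C[C@@]2(C)[C@H](CC[C@@H](OC(=O)C=C(C)C)[C@@H]2C)[C@@H](OC(=O)/C(C)=C\C)C1=O | target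

## Step count and risks

Total step count: 20. Longest linear sequence: 13 (steps 1–5, then 13–20).

**Step 13 (cuprate addition and Michael trapping).** The tetrasubstituted enolate is hindered, the acceptor polymerises easily, and attack at C5 anti to the new methyl is syn-axial to the silyloxy group, so yield and the C5 ratio may suffer. The fallback sets out from 6 and comes back at 20. The cuprate adduct of 6 is trapped with Me3SiCl/Et3N and isolated as trimethylsilyl enol ether F1. A Mukaiyama–Michael addition of F1 to but-3-en-2-one (TiCl4, Ti(Oi-Pr)4, CH2Cl2, −78 °C) through an open transition state then gives diketone 20 directly. Diketone 20 is cyclised to 22 under the conditions of step 14.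

**Step 15 (Pd-catalysed α'-alkenylation).** Coupling may be slow, may occur at the γ-position through enolate equilibration, or the product may conjugate to the isopropylidene dienone. The fallback sets out from 22 and comes back at 26. The zinc enolate of 22 (LiN(i-Pr)2, ZnCl2, THF, −78 °C) is added to acetone in an aldol reaction to give tertiary aldol carbinol F2. Kinetic dehydration of F2 toward the methyl groups (SOCl2, pyridine, −20 °C) gives 26; any conjugated isomer is removed by chromatography.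

**Step 16 (Cu–H 1,4-reduction).** The β-carbon is flanked by the quaternary centre, and hydride may arrive anti to the angular methyl, giving the trans-fused isomer. The fallback sets out from 22 and comes back at 30. Enone 22 is hydrogenated (H2, Pd/C, EtOAc) to cis-decalone F3. Thermodynamic silylation (Me3SiOTf, Et3N, CH2Cl2, 0 °C), which in cis-fused decalones enolises toward the ring fusion, gives trimethylsilyl enol ether F4. Rubottom oxidation (m-CPBA, NaHCO3; then citric acid, MeOH) gives hydroxy ketone F5, and Et3SiCl/imidazole gives triethylsilyl ether F6. The zinc-enolate alkenylation of step 15 at the only free α-carbon (C7) gives isopropenyl ketone F7, which forms directly as the equatorial 7β isomer. Selective removal of the triethylsilyl group (AcOH/THF/H2O) returns 30.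

## Further compounds

F1 | step 13 | tert-butyl{[(1R,2R)-2,3-dimethyl-4-(trimethylsilyloxy)cyclohex-3-en-1-yl]oxy}dimethylsilane | C[Si](C)(C)OC1=C(C)[C@@H](C)[C@H](O[Si](C)(C)C(C)(C)C)CC1
F2 | step 15 | (3S,4aR,5R,6R)-6-[(tert-butyldimethylsilyl)oxy]-3-(2-hydroxypropan-2-yl)-4a,5-dimethyl-4,4a,5,6,7,8-hexahydronaphthalen-2(3H)-one | O=C1[C@H](C(C)(C)O)C[C@]2(C)[C@@H](C)[C@H](O[Si](C)(C)C(C)(C)C)CCC2=C1
F3 | step 16 | (4aS,5R,6R,8aR)-6-[(tert-butyldimethylsilyl)oxy]-4a,5-dimethyloctahydronaphthalen-2(1H)-one (cis-fused, 10βH) | C1C[C@@]2(C)[C@H](CC[C@@H](O[Si](C)(C)C(C)(C)C)[C@@H]2C)CC1=O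
F4 | step 16 | C8–C9 trimethylsilyl enol ether of F3 (cis-fused, 10βH) | C1C[C@@]2(C)[C@H](CC[C@@H](O[Si](C)(C)C(C)(C)C)[C@@H]2C)C=C1O[Si](C)(C)C
F5 | step 16 | (1R,4aR,5R,6R,8aS)-6-[(tert-butyldimethylsilyl)oxy]-1-hydroxy-4a,5-dimethyloctahydronaphthalen-2(1H)-one | C1C[C@@]2(C)[C@H](CC[C@@H](O[Si](C)(C)C(C)(C)C)[C@@H]2C)[C@@H](O)C1=O
F6 | step 16 | (1R,4aR,5R,6R,8aS)-6-[(tert-butyldimethylsilyl)oxy]-4a,5-dimethyl-1-[(triethylsilyl)oxy]octahydronaphthalen-2(1H)-one | C1C[C@@]2(C)[C@H](CC[C@@H](O[Si](C)(C)C(C)(C)C)[C@@H]2C)[C@@H](O[Si](CC)(CC)CC)C1=O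
F7 | step 16 | (1R,3R,4aR,5R,6R,8aS)-6-[(tert-butyldimethylsilyl)oxy]-4a,5-dimethyl-3-(prop-1-en-2-yl)-1-[(triethylsilyl)oxy]octahydronaphthalen-2(1H)-one | C=C(C)[C@H]1C[C@@]2(C)[C@H](CC[C@@H](O[Si](C)(C)C(C)(C)C)[C@@H]2C)[C@@H](O[Si](CC)(CC)CC)C1=O
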